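The route rests on opening the central benzene ring (C4a, C5, C6, C7, C8, C8a) at C4a–C5 and C6–C7. Its meta-related oxygens on C7 and C8a mark C7–C8–C8a–C4a as a chain-extended acetoacetate, while C5 with its methyl and C6 with the acyl carbon of the later pyranone come from pent-3-yn-2-one. One Diels–Alder benzannulation therefore delivers the fully substituted arene with every substituent placed, leaving the C4 stereocentre, set beforehand by desymmetrising a 3-arylglutaric anhydride, untouched. The precursor is a 1-methoxy-1,3-bis(trimethylsilyloxy)butadiene carrying the CH(aryl)CH2CO2Me chain on its nucleophilic terminus; the spectator ester is methyl, so the methanolysis hemiester is used without ester exchange.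

Key step: step 6

Remark on numbering: locants C2–C8a are those of the chroman-2-one core of the target. The descriptor at the single stereocentre switches between R and S along the route by CIP priority only; its spatial arrangement never changes.

Assumption: the quinine-derived sulfonamide catalyst of step 3 is taken to open anhydride 5 at the carbonyl that gives (R)-6. The sense is to be checked on the first batch; if it is the opposite one, the quinidine-derived pseudoenantiomer is used and nothing else changes.

Step 1
Reactants: 1 4-benzyloxybenzaldehyde; 2 ethyl acetoacetate (2.1 equiv)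
Product: 4 3-[4-(benzyloxy)phenyl]pentanedioic acid, via bis-acetoacetate adduct 3 (not isolated)
Conditions: piperidine (cat.), EtOH, rt; then 50% aq NaOH, 90 °C; then aq HCl to pH 1
Reagents that add atoms: sodium hydroxide, [Na+].[OH-]
Why: Knoevenagel condensation and Michael addition of a second acetoacetate give the bis-adduct (open-chain or as its ring-closed aldol form), and hot concentrated hydroxide then strips both acetyl groups by retro-Claisen cleavage and saponifies the esters, the classical entry to 3-arylglutaric acids, which the aryl benzyl ether tolerates.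

Step 2
Reactants: 4 3-[4-(benzyloxy)phenyl]pentanedioic acid
Product: 5 4-[4-(benzyloxy)phenyl]oxane-2,6-dione
Conditions: Ac2O, 120 °C; evaporate, crystallise
Reagents that add atoms: none
Why: Cyclodehydration of a glutaric acid to its six-membered anhydride through the mixed anhydride is routine and affects no other group.

Step 3
Reactants: 5 4-[4-(benzyloxy)phenyl]oxane-2,6-dione
Product: 6 (3R)-3-[4-(benzyloxy)phenyl]-5-methoxy-5-oxopentanoic acid
Conditions: MeOH (10 equiv), N-(9-deoxy-epi-quinin-9-yl)-3,5-bis(trifluoromethyl)benzenesulfonamide (10 mol%), MTBE, rt to −20 °C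
Reagents that add atoms: methanol, CO
Why: Organocatalytic desymmetrising alcoholysis of a prochiral anhydride, in which the quinuclidine nitrogen delivers methanol by general-base catalysis while the sulfonamide N–H binds one of the two enantiotopic carbonyls, so that the catalyst pocket decides which carbonyl is opened and thereby sets C3 (the later C4).

Step 4
Reactants: 6 (3R)-3-[4-(benzyloxy)phenyl]-5-methoxy-5-oxopentanoic acid; 7 potassium methyl malonate
Product: 9 dimethyl (5R)-5-[4-(benzyloxy)phenyl]-3-oxoheptanedioate, via acyl imidazolide 8 (not isolated)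
Conditions: CDI, THF, rt; then 7, MgCl2, Et3N, THF/MeCN, rt to 40 °C; then 1 M HCl
Reagents that add atoms: none
Why: Masamune–Brooks homologation, in which the acyl imidazolide C-acylates the magnesium enolate of the malonate half-ester and the adduct decarboxylates on acidification, under conditions that leave the methyl ester and the stereocentre (β to every carbonyl, not enolisable) alone.

Step 5
Reactants: 9 dimethyl (5R)-5-[4-(benzyloxy)phenyl]-3-oxoheptanedioate
Product: 11 methyl (3S,4Z)-3-[4-(benzyloxy)phenyl]-7-methoxy-5,7-bis(trimethylsilyloxy)hepta-4,6-dienoate, via mono-silyl enol ether 10 (not isolated)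
Conditions: TMSOTf (2.2 equiv), Et3N (2.6 equiv), Et2O, 0 °C to rt; decant from the ammonium salt under argon, evaporate, use crude
Reagents that add atoms: trimethylsilyl trifluoromethanesulfonate, C[Si](C)(C)OS(=O)(=O)C(F)(F)F
Why: Double soft enolisation of a β-keto ester with silyl triflate and amine gives the 1-alkoxy-1,3-bis(silyloxy)diene in one flask, the second silylation taking place at the β-silyloxy enoate carbonyl, which as a vinylogous carbonate is far more Lewis basic than the isolated methyl ester, so the spectator ester is not enolised, no strong base is needed and the bulky chain settles on the outside (4Z) of the diene.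

Step 6
Reactants: 11 methyl (3S,4Z)-3-[4-(benzyloxy)phenyl]-7-methoxy-5,7-bis(trimethylsilyloxy)hepta-4,6-dienoate; 12 pent-3-yn-2-one (3 equiv)
Product: 15 methyl (3R)-3-(3-acetyl-4,6-dihydroxy-2-methylphenyl)-3-[4-(benzyloxy)phenyl]propanoate, via cycloadduct 13 (not isolated), via bis-silyl ether 14 (not isolated)
Conditions: PhMe (2 M), 90 °C, sealed tube, argon; then 1 M HCl, THF, rt
Reagents that add atoms: none
Why: This is a normal-demand, strongly polarised and asynchronous [4+2] cycloaddition in which the diene terminus remote from the ketene acetal (future C4a) bonds to the methyl-bearing β-carbon of the ynone (C5) ahead of bond formation between the acetal carbon (C7) and the α-carbon (C6), giving cyclohexa-1,4-diene 13, which loses methanol across C4a–H and C7–OMe to give arene 14 before aqueous acid frees both phenols. The closest known reaction type is the cycloaddition of 1-alkoxy-1,3-bis(silyloxy)butadienes with acetylenic ketones and esters followed by aromatisation to resorcinols. The central benzene ring is closed by an intermolecular [4+2] cycloaddition that makes C4a–C5 and C6–C7 in one event, not by cyclisation of a tethered chain. No stereocentre is created, since the sp3 centres at C4a and C7 of 13 vanish on aromatisation, and C4 is a bystander whose hydrogen cannot migrate because the chain sits on the outside of the diene, where a 1,5-hydrogen shift is geometrically impossible. The only selectivity needed is regiochemical, and it is secured by pairing the largest HOMO coefficient of the diene (the C4a terminus, pushed by three oxygen donors) with the largest LUMO coefficient of the ynone (its β-carbon), which puts the methyl on C5 and the acetyl on C6 next to the C7 oxygen. The hydrolytic work-up cleaves any remaining silyl ketal before ionisation, so methanol and not silanol leaves C7 and O7 ends as a free phenol; any lactone 16 formed already at this stage is simply carried into step 7.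

Step 7
Reactants: 15 methyl (3R)-3-(3-acetyl-4,6-dihydroxy-2-methylphenyl)-3-[4-(benzyloxy)phenyl]propanoate
Product: 16 (4R)-6-acetyl-4-[4-(benzyloxy)phenyl]-7-hydroxy-5-methyl-3,4-dihydro-2H-chromen-2-one
Conditions: p-TsOH·H2O (5 mol%), PhMe, 60 °C
Reagents that add atoms: none
Why: Acid-catalysed intramolecular transesterification (lactonisation) closes the six-membered dihydrocoumarin ring with loss of methanol, only the O8a phenol being within reach of the ester, and the mild acid should not ionise the diarylmethine C4.

Step 8
Reactants: 16 (4R)-6-acetyl-4-[4-(benzyloxy)phenyl]-7-hydroxy-5-methyl-3,4-dihydro-2H-chromen-2-one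
Product: 17 (4R)-6-acetyl-7-(benzyloxy)-4-[4-(benzyloxy)phenyl]-5-methyl-3,4-dihydro-2H-chromen-2-one
Conditions: BnBr, K2CO3, dry acetone, 50 °C
Reagents that add atoms: benzyl bromide, BrCc1ccccc1
Why: Williamson etherification of the only free phenol (its hydrogen bond to the acetyl group is broken by carbonate) under anhydrous conditions that offer no nucleophile to open the aryl lactone and no base able to deprotonate C4.

Step 9
Reactants: 17 (4R)-6-acetyl-7-(benzyloxy)-4-[4-(benzyloxy)phenyl]-5-methyl-3,4-dihydro-2H-chromen-2-one
Product: 18 (4R)-7-(benzyloxy)-4-[4-(benzyloxy)phenyl]-5-methyl-6-[1-(trimethylsilyloxy)ethenyl]-3,4-dihydro-2H-chromen-2-one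
Conditions: TMSOTf (1.3 equiv), Et3N (2 equiv), CH2Cl2, 0 °C; hexane extraction, use crude
Reagents that add atoms: trimethylsilyl trifluoromethanesulfonate, C[Si](C)(C)OS(=O)(=O)C(F)(F)F
Why: Soft enolisation with silyl triflate and amine converts the methyl ketone, the more Lewis-basic and more acidic carbonyl, into its silyl enol ether much faster than the lactone, and avoids amide bases that would turn the aryl ester into an enolate prone to ketene formation.

Step 10
Reactants: 18 (4R)-7-(benzyloxy)-4-[4-(benzyloxy)phenyl]-5-methyl-6-[1-(trimethylsilyloxy)ethenyl]-3,4-dihydro-2H-chromen-2-one; 19 malonyl dichloride (1.2 equiv)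
Product: 21 (4R)-7-(benzyloxy)-4-[4-(benzyloxy)phenyl]-6-(4-hydroxy-2-oxo-2H-pyran-6-yl)-5-methyl-3,4-dihydro-2H-chromen-2-one, via diketo acid chloride 20 (not isolated)
Conditions: Et2O/CH2Cl2, −78 °C to rt
Reagents that add atoms: none
Why: In this silyl enol ether–malonyl dichloride pyranone annulation the unhindered methylene terminus of the enol ether is C-acylated with loss of chlorotrimethylsilane and the enol oxygen of the resulting 1,3-diketone then closes onto the second acyl chloride to give the 4-hydroxy-2-pyranone, all without base and so without risk to the lactone, the benzyl ethers or C4.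

Step 11
Reactants: 21 (4R)-7-(benzyloxy)-4-[4-(benzyloxy)phenyl]-6-(4-hydroxy-2-oxo-2H-pyran-6-yl)-5-methyl-3,4-dihydro-2H-chromen-2-one
Product: 22 (4R)-7-(benzyloxy)-4-[4-(benzyloxy)phenyl]-6-(4-methoxy-2-oxo-2H-pyran-6-yl)-5-methyl-3,4-dihydro-2H-chromen-2-one
Conditions: Me2SO4 (1.2 equiv), K2CO3, dry acetone, rt to 40 °C
Reagents that add atoms: dimethyl sulfate, COS(=O)(=O)OC
Why: O-Methylation of the 4-hydroxy-2-pyranone, a vinylogous carboxylic acid and the only acidic OH left, with a hard methylating agent under carbonate should favour the 4-methoxy-2-pyranone over the 2-methoxy-4-pyranone isomer.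

Step 12
Reactants: 22 (4R)-7-(benzyloxy)-4-[4-(benzyloxy)phenyl]-6-(4-methoxy-2-oxo-2H-pyran-6-yl)-5-methyl-3,4-dihydro-2H-chromen-2-one
Product: 23 (4R)-7-hydroxy-4-(4-hydroxyphenyl)-6-(4-methoxy-2-oxo-2H-pyran-6-yl)-5-methyl-3,4-dihydro-2H-chromen-2-one
Conditions: H2 (1 atm), 10% Pd/C, EtOAc/THF, rt; stop at full debenzylation
Reagents that add atoms: none
Why: Catalytic hydrogenolysis removes both aryl benzyl ethers under neutral conditions that should leave the lactone, the C4 stereocentre and, at atmospheric pressure and short contact time, the 4-methoxy-2-pyranone intact.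

Compound list
1 | 4-benzyloxybenzaldehyde | O=Cc1ccc(OCc2ccccc2)cc1 | starting material
2 | ethyl acetoacetate | CCOC(=O)CC(C)=O | starting material
3 | diethyl 2,4-diacetyl-3-[4-(benzyloxy)phenyl]pentanedioate (diastereomer mixture) | CCOC(=O)C(C(C)=O)C(c1ccc(OCc2ccccc2)cc1)C(C(C)=O)C(=O)OCC | intermediate (not isolated)
4 | 3-[4-(benzyloxy)phenyl]pentanedioic acid | OC(=O)CC(c1ccc(OCc2ccccc2)cc1)CC(=O)O | intermediate
5 | 4-[4-(benzyloxy)phenyl]oxane-2,6-dione | O=C1CC(c2ccc(OCc3ccccc3)cc2)CC(=O)O1 | intermediate
6 | (3R)-3-[4-(benzyloxy)phenyl]-5-methoxy-5-oxopentanoic acid | OC(=O)C[C@@H](c1ccc(OCc2ccccc2)cc1)CC(=O)OC | intermediate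
7 | potassium methyl malonate (potassium 3-methoxy-3-oxopropanoate) | COC(=O)CC(=O)[O-].[K+] | starting material
8 | methyl (3R)-3-[4-(benzyloxy)phenyl]-5-(1H-imidazol-1-yl)-5-oxopentanoate | O=C(C[C@@H](c1ccc(OCc2ccccc2)cc1)CC(=O)OC)n1ccnc1 | intermediate (not isolated)
9 | dimethyl (5R)-5-[4-(benzyloxy)phenyl]-3-oxoheptanedioate | COC(=O)CC(=O)C[C@@H](c1ccc(OCc2ccccc2)cc1)CC(=O)OC | intermediate
10 | dimethyl (5R)-5-[4-(benzyloxy)phenyl]-3-(trimethylsilyloxy)hept-2-enedioate (enoate geometry immaterial) | COC(=O)C=C(O[Si](C)(C)C)C[C@@H](c1ccc(OCc2ccccc2)cc1)CC(=O)OC | intermediate (not isolated)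
11 | methyl (3S,4Z)-3-[4-(benzyloxy)phenyl]-7-methoxy-5,7-bis(trimethylsilyloxy)hepta-4,6-dienoate (ketene acetal geometry immaterial) | COC(O[Si](C)(C)C)=C/C(O[Si](C)(C)C)=C/[C@@H](c1ccc(OCc2ccccc2)cc1)CC(=O)OC | intermediate
12 | pent-3-yn-2-one | CC#CC(C)=O | starting material
13 | methyl (3S)-3-[3-acetyl-4-methoxy-2-methyl-4,6-bis(trimethylsilyloxy)cyclohexa-2,5-dien-1-yl]-3-[4-(benzyloxy)phenyl]propanoate (mixture at the two transient ring centres) | COC1(O[Si](C)(C)C)C=C(O[Si](C)(C)C)C([C@@H](c2ccc(OCc3ccccc3)cc2)CC(=O)OC)C(C)=C1C(C)=O | intermediate (not isolated)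
14 | methyl (3R)-3-[3-acetyl-2-methyl-4,6-bis(trimethylsilyloxy)phenyl]-3-[4-(benzyloxy)phenyl]propanoate | CC(=O)c1c(O[Si](C)(C)C)cc(O[Si](C)(C)C)c([C@@H](c2ccc(OCc3ccccc3)cc2)CC(=O)OC)c1C | intermediate (not isolated)
15 | methyl (3R)-3-(3-acetyl-4,6-dihydroxy-2-methylphenyl)-3-[4-(benzyloxy)phenyl]propanoate | CC(=O)c1c(O)cc(O)c([C@@H](c2ccc(OCc3ccccc3)cc2)CC(=O)OC)c1C | intermediate
16 | (4R)-6-acetyl-4-[4-(benzyloxy)phenyl]-7-hydroxy-5-methyl-3,4-dihydro-2H-chromen-2-one | CC(=O)c1c(O)cc2c(c1C)[C@@H](c1ccc(OCc3ccccc3)cc1)CC(=O)O2 | intermediate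
17 | (4R)-6-acetyl-7-(benzyloxy)-4-[4-(benzyloxy)phenyl]-5-methyl-3,4-dihydro-2H-chromen-2-one | CC(=O)c1c(OCc2ccccc2)cc3c(c1C)[C@@H](c1ccc(OCc4ccccc4)cc1)CC(=O)O3 | intermediate
18 | (4R)-7-(benzyloxy)-4-[4-(benzyloxy)phenyl]-5-methyl-6-[1-(trimethylsilyloxy)ethenyl]-3,4-dihydro-2H-chromen-2-one | C=C(O[Si](C)(C)C)c1c(OCc2ccccc2)cc3c(c1C)[C@@H](c1ccc(OCc4ccccc4)cc1)CC(=O)O3 | intermediate
19 | malonyl dichloride | O=C(Cl)CC(=O)Cl | starting material
20 | 5-[(4R)-7-(benzyloxy)-4-[4-(benzyloxy)phenyl]-5-methyl-2-oxo-3,4-dihydro-2H-chromen-6-yl]-3,5-dioxopentanoyl chloride | O=C(Cl)CC(=O)CC(=O)c1c(OCc2ccccc2)cc3c(c1C)[C@@H](c1ccc(OCc4ccccc4)cc1)CC(=O)O3 | intermediate (not isolated)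
21 | (4R)-7-(benzyloxy)-4-[4-(benzyloxy)phenyl]-6-(4-hydroxy-2-oxo-2H-pyran-6-yl)-5-methyl-3,4-dihydro-2H-chromen-2-one | O=c1cc(O)cc(-c2c(OCc3ccccc3)cc4c(c2C)[C@@H](c2ccc(OCc5ccccc5)cc2)CC(=O)O4)o1 | intermediate
22 | (4R)-7-(benzyloxy)-4-[4-(benzyloxy)phenyl]-6-(4-methoxy-2-oxo-2H-pyran-6-yl)-5-methyl-3,4-dihydro-2H-chromen-2-one | COc1cc(-c2c(OCc3ccccc3)cc4c(c2C)[C@@H](c2ccc(OCc5ccccc5)cc2)CC(=O)O4)oc(=O)c1 | intermediate
23 | (4R)-7-hydroxy-4-(4-hydroxyphenyl)-6-(4-methoxy-2-oxo-2H-pyran-6-yl)-5-methyl-3,4-dihydro-2H-chromen-2-one | COc1cc(-c2c(O)cc3c(c2C)[C@@H](c2ccc(O)cc2)CC(=O)O3)oc(=O)c1 | target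

Total step count: 12
Longest linear sequence: 12 steps (1 to 23); compounds 2, 7, 12 and 19 are purchased and enter directly.

Steps most likely to fail

Step 6 (key cycloaddition). Both bond-forming termini are hindered (branched chain on C4a, methyl on C5). Ring formation may therefore be slower than loss of the silyl groups from the diene, and the keto ester would be returned without any arene. The fallback keeps the two bonds but swaps the 2π partner for its more electrophilic allene isomer. Commercial pent-4-yn-2-ol is oxidised with Dess–Martin periodinane to pent-4-yn-2-one F1, which a trace of Et3N isomerises to penta-3,4-dien-2-one F2. Diene 11 adds across the conjugated C=C of F2 (PhMe, 20–60 °C), the central sp carbon bonding to C4a and the acyl-bearing carbon to C7, to give exo-methylene cycloadduct F3. Work-up with 1 M HCl in THF removes methanol and the silyl groups, and the exocyclic double bond moves into the ring, so the sequence sets out from 11 and returns at 15. Cycloadditions of bis(silyloxy)dienes with acceptor-substituted allenes that end in methyl- or CH2-substituted arenes are a known reaction type.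

Step 10 (pyranone annulation). The hydrogen chloride released may protodesilylate the enol ether back to the ketone, or acylation may stop at the open-chain stage, so the ring would not close cleanly. The fallback builds the ring in two discrete stages from ketone 17. Magnesium-mediated soft enolisation (MgBr2·OEt2, i-Pr2NEt, CH2Cl2, 0 °C) and C-acylation with methyl 3-chloro-3-oxopropanoate give methyl 5-[(4R)-7-(benzyloxy)-4-[4-(benzyloxy)phenyl]-5-methyl-2-oxo-3,4-dihydro-2H-chromen-6-yl]-3,5-dioxopentanoate F4. Cyclisation of this 3,5-dioxo ester with DBU in dry toluene at 80 °C (enol oxygen onto the ester) returns to the route at 21. Both stages are known reaction types and avoid amide bases.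

Step 3 (desymmetrisation). Discrimination between the two enantiotopic carbonyls may be insufficient, or of the wrong sense, with this para-benzyloxyaryl substrate, leaving an enantiomeric excess too low to upgrade by crystallisation. The fallback moves the stereo-determining event to an enzyme. Diacid 4 is esterified (MeOH, H2SO4 cat., reflux) to dimethyl 3-[4-(benzyloxy)phenyl]pentanedioate F5. One enantiotopic ester group is then hydrolysed in pH 7–8 buffer with co-solvent by a hydrolase chosen by screening for the (R)-hemiester (pig liver esterase, α-chymotrypsin, Candida antarctica lipase B). Enzymatic desymmetrisation of dimethyl 3-arylglutarates is known chemistry, and the sequence sets out from 4 and returns at 6.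

Further compounds
F1 | step 6 | pent-4-yn-2-one | CC(=O)CC#C
F2 | step 6 | penta-3,4-dien-2-one | CC(=O)C=C=C
F3 | step 6 | methyl (3S)-3-[5-acetyl-4-methoxy-6-methylidene-2,4-bis(trimethylsilyloxy)cyclohex-2-en-1-yl]-3-[4-(benzyloxy)phenyl]propanoate (mixture at the three transient ring centres) | COC1(O[Si](C)(C)C)C=C(O[Si](C)(C)C)C([C@@H](c2ccc(OCc3ccccc3)cc2)CC(=O)OC)C(=C)C1C(C)=O
F4 | step 10 | methyl 5-[(4R)-7-(benzyloxy)-4-[4-(benzyloxy)phenyl]-5-methyl-2-oxo-3,4-dihydro-2H-chromen-6-yl]-3,5-dioxopentanoate | COC(=O)CC(=O)CC(=O)c1c(OCc2ccccc2)cc3c(c1C)[C@@H](c1ccc(OCc4ccccc4)cc1)CC(=O)O3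
F5 | step 3 | dimethyl 3-[4-(benzyloxy)phenyl]pentanedioate | COC(=O)CC(c1ccc(OCc2ccccc2)cc1)CC(=O)OC
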